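**Retrosynthetic overview**
1. The side-chain carbinol is cut at C3'–C4' (asymmetric Nozaki–Hiyama–Kishi isopropenylation of an aldehyde); CH2OH comes from a Morita–Baylis–Hillman reaction and the enol ester from O-acylation of an aldehyde enolate.
2. The cis acetonyl and 2-oxoethyl arms come from ozonolysis of a cis-fused methylcyclohexene (an isoprene unit).
3. Key step: the quaternary carbon (its methyl group and its bond to the side chain) is made by hydrogen-atom-transfer radical conjugate addition of an exocyclic methylene to acrolein, steered by the neighbouring ring-fusion centre.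
4. The bicycle comes from a Diels–Alder reaction of isoprene with (R)-4-silyloxycyclohept-2-enone, itself made by asymmetric Kornblum–DeLaMare rearrangement of cycloheptadiene endoperoxide.
5. Ring order: the seven-membered ring is in the first starting material; a temporary six-membered ring is fused on in step 3 and cleaved in step 8.

Assumption: in steps 2 and 12 the antipode of the chiral catalyst or ligand that gives the drawn configuration is used (both antipodes are available).

**Step 1**
Reactants: 1 cyclohepta-1,3-diene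
Product: 2 6,7-dioxabicyclo[3.2.2]non-8-ene (meso endoperoxide)
Conditions: O2, tetraphenylporphyrin (0.5 mol%), visible light, CH2Cl2, 0 °C
Reagents that add atoms: dioxygen, O=O
Why: [4+2] cycloaddition of singlet oxygen to the cyclic diene gives the meso endoperoxide, which places oxygen on the two ring carbons that become the ring ketone carbon and the quaternary carbon.

**Step 2**
Reactants: 2 6,7-dioxabicyclo[3.2.2]non-8-ene
Product: 4 (R)-4-(tert-butyldimethylsilyloxy)cyclohept-2-en-1-one, via hydroxy enone 3 (not isolated)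
Conditions: 9-O-acetyl-6'-hydroxy cinchona alkaloid catalyst (5 mol%), CH2Cl2, rt; then imidazole, TBSCl, 0 °C → rt
Reagents that add atoms: tert-butyldimethylsilyl chloride, CC(C)(C)[Si](C)(C)Cl
Why: Enantioselective Kornblum–DeLaMare rearrangement, in which the chiral base removes one of the two enantiotopic bridgehead hydrogens of the meso peroxide and so sets the (R)-carbinol centre that later steers the cycloaddition; the alcohol is silylated in the same flask.

**Step 3**
Reactants: 4 (R)-4-(tert-butyldimethylsilyloxy)cyclohept-2-en-1-one; 5 isoprene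
Product: 6 (4aR,5R,9aS)-5-(tert-butyldimethylsilyloxy)-3-methyl-1,4,4a,5,6,7,8,9a-octahydro-9H-benzo[7]annulen-9-one
Conditions: isoprene (5 equiv), EtAlCl2 (0.3 equiv), toluene, −40 → 0 °C, cold quench
Reagents that add atoms: none
Why: Lewis-acid-catalysed Diels–Alder reaction with "para" orientation (the isoprene CH2 next to C–Me bonds to the enone β-carbon), in which the diene adds anti to the silyloxy group and suprafacially, so both ring-fusion centres (the future C6 and C7) are set cis in the temporary six-membered ring.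

**Step 4**
Reactants: 6 (4aR,5R,9aS)-5-(tert-butyldimethylsilyloxy)-3-methyl-1,4,4a,5,6,7,8,9a-octahydro-9H-benzo[7]annulen-9-one
Product: 7 (4aR,5R,9aS)-5-(tert-butyldimethylsilyloxy)-3-methyl-9-methylidene-4,4a,5,6,7,8,9,9a-octahydro-1H-benzo[7]annulene
Conditions: Zn, CH2Br2, TiCl4, THF/CH2Cl2, 0 °C → rt
Reagents that add atoms: dibromomethane, BrCBr
Why: Takai–Lombardo methylenation, whose non-basic gem-dimetallic reagent converts the ketone into the exocyclic methylene without enolising the adjacent cis ring-fusion centre; no new stereocentre.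

**Step 5**
Reactants: 7 (4aR,5R,9aS)-5-(tert-butyldimethylsilyloxy)-3-methyl-9-methylidene-4,4a,5,6,7,8,9,9a-octahydro-1H-benzo[7]annulene; 8 acrolein
Product: 10 (4aR,5R,9R,9aS)-9-[2-(1,3-dioxolan-2-yl)ethyl]-3,9-dimethyl-4,4a,5,6,7,8,9,9a-octahydro-1H-benzo[7]annulen-5-ol, via aldehyde 9 (not isolated)
Conditions: acrolein (3 equiv), Fe(acac)3 (0.5 equiv), PhSiH3 (2.5 equiv), EtOH/ethylene glycol 5:1, 60 °C; then p-TsOH·H2O, ethylene glycol, 50 °C
Reagents that add atoms: ethylene glycol, OCCO
Why: Metal-hydride hydrogen-atom-transfer Giese reaction (Baran-type reductive olefin coupling), in which the iron hydride gives H• to the =CH2 terminus (which becomes the quaternary methyl) and the tertiary ring radical adds to acrolein on the convex face, anti to the cyclohexene CH2 on the neighbouring ring-fusion carbon, which sets the quaternary centre with methyl cis to both arms; the 1,1-disubstituted exocyclic alkene is expected to react ahead of the trisubstituted ring alkene, and the acid then closes the dioxolane and removes the silyl group.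

**Step 6**
Reactants: 10 (4aR,5R,9R,9aS)-9-[2-(1,3-dioxolan-2-yl)ethyl]-3,9-dimethyl-4,4a,5,6,7,8,9,9a-octahydro-1H-benzo[7]annulen-5-ol
Product: 11 (4aR,9R,9aS)-9-[2-(1,3-dioxolan-2-yl)ethyl]-3,9-dimethyl-1,4,4a,6,7,8,9,9a-octahydro-5H-benzo[7]annulen-5-one
Conditions: nPr4N[RuO4] (5 mol%), N-methylmorpholine N-oxide, 4 Å sieves, CH2Cl2, rt
Reagents that add atoms: none
Why: Ley–Griffith oxidation turns the steering carbinol into the ring ketone under neutral conditions that leave the acetal and the ring-fusion centre alpha to the new ketone untouched.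

**Step 7**
Reactants: 11 (4aR,9R,9aS)-9-[2-(1,3-dioxolan-2-yl)ethyl]-3,9-dimethyl-1,4,4a,6,7,8,9,9a-octahydro-5H-benzo[7]annulen-5-one
Product: 13 (4aR,9S,9aS)-9-[2-(1,3-dioxolan-2-yl)ethyl]-3,9-dimethyl-1,4,4a,8,9,9a-hexahydro-5H-benzo[7]annulen-5-one, via trimethylsilyl enol ether 12 (not isolated)
Conditions: LDA, TMSCl, THF, −78 °C; then Pd(OAc)2 (1.1 equiv), MeCN, rt
Reagents that add atoms: none
Why: Saegusa–Ito dehydrogenation, in which kinetic deprotonation takes the CH2 side of the ketone (not the ring-fusion CH, so that centre is not epimerised) and palladium acetate turns the silyl enol ether into the enone of the target.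

**Step 8**
Reactants: 13 (4aR,9S,9aS)-9-[2-(1,3-dioxolan-2-yl)ethyl]-3,9-dimethyl-1,4,4a,8,9,9a-hexahydro-5H-benzo[7]annulen-5-one
Product: 14 (5S,6S,7R)-5-[2-(1,3-dioxolan-2-yl)ethyl]-5-methyl-6-(2-oxoethyl)-7-(2-oxopropyl)cyclohept-2-en-1-one
Conditions: O3 (about 1 equiv, stopped at the first trace of blue), CH2Cl2, −78 °C; then PPh3, −78 °C → rt; used crude
Reagents that add atoms: ozone, [O-][O+]=O
Why: Ozonolysis, in which ozone attacks the electron-rich trisubstituted ring alkene far faster than the electron-poor enone, and cleavage of the temporary ring releases the acetonyl arm (from the C–Me carbon) and the 2-oxoethyl arm, which stay cis because neither ring-fusion centre is touched.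

**Step 9**
Reactants: 14 (5S,6S,7R)-5-[2-(1,3-dioxolan-2-yl)ethyl]-5-methyl-6-(2-oxoethyl)-7-(2-oxopropyl)cyclohept-2-en-1-one; 15 3-methylbut-2-enoyl chloride
Product: 16 (5S,6S,7R)-5-[2-(1,3-dioxolan-2-yl)ethyl]-5-methyl-6-[(E)-2-(3-methylbut-2-enoyloxy)ethenyl]-7-(2-oxopropyl)cyclohept-2-en-1-one
Conditions: Et3N, DMAP (10 mol%), CH2Cl2, 0 °C → rt
Reagents that add atoms: none
Why: Enol esterification by O-acylation of the aldehyde enolate, in which only the aldehyde is enolised by the amine base and the (E)-enol ester is favoured because the (Z)-isomer suffers allylic strain against the crowded C6; no stereocentre changes.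

**Step 10**
Reactants: 16 (5S,6S,7R)-5-[2-(1,3-dioxolan-2-yl)ethyl]-5-methyl-6-[(E)-2-(3-methylbut-2-enoyloxy)ethenyl]-7-(2-oxopropyl)cyclohept-2-en-1-one; 17 formaldehyde
Product: 18 (5S,6S,7R)-5-[2-(1,3-dioxolan-2-yl)ethyl]-2-(hydroxymethyl)-5-methyl-6-[(E)-2-(3-methylbut-2-enoyloxy)ethenyl]-7-(2-oxopropyl)cyclohept-2-en-1-one
Conditions: aq. HCHO (3 equiv), PBu3 (0.3 equiv), THF, rt
Reagents that add atoms: none
Why: Morita–Baylis–Hillman reaction, in which the phosphine adds reversibly to the unhindered enone β-carbon, the enolate adds to formaldehyde and elimination returns the 2-(hydroxymethyl)enone, while the soft phosphine leaves the enol ester alone.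

**Step 11**
Reactants: 18 (5S,6S,7R)-5-[2-(1,3-dioxolan-2-yl)ethyl]-2-(hydroxymethyl)-5-methyl-6-[(E)-2-(3-methylbut-2-enoyloxy)ethenyl]-7-(2-oxopropyl)cyclohept-2-en-1-one
Product: 19 (5S,6S,7R)-2-(hydroxymethyl)-5-methyl-6-[(E)-2-(3-methylbut-2-enoyloxy)ethenyl]-5-(3-oxopropyl)-7-(2-oxopropyl)cyclohept-2-en-1-one
Conditions: p-TsOH·H2O (10 mol%), acetone/H2O 10:1, rt
Reagents that add atoms: water, O
Why: Acid-catalysed acetal hydrolysis frees the side-chain aldehyde under conditions mild enough for the enol ester and the allylic alcohol.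

**Step 12**
Reactants: 19 (5S,6S,7R)-2-(hydroxymethyl)-5-methyl-6-[(E)-2-(3-methylbut-2-enoyloxy)ethenyl]-5-(3-oxopropyl)-7-(2-oxopropyl)cyclohept-2-en-1-one; 20 2-bromopropene
Product: 21 (5S,6S,7R)-2-(hydroxymethyl)-5-[(3R)-3-hydroxy-4-methylpent-4-en-1-yl]-5-methyl-6-[(E)-2-(3-methylbut-2-enoyloxy)ethenyl]-7-(2-oxopropyl)cyclohept-2-en-1-one
Conditions: CrCl2 (10 mol%), Kishi oxazoline–sulfonamide ligand (11 mol%), Et3N (20 mol%), NiCl2·(2,9-dimethyl-1,10-phenanthroline) (2 mol%), Mn (2 equiv), Cp2ZrCl2 (1.1 equiv), LiCl, MeCN, rt; aq. citric acid work-up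
Reagents that add atoms: none
Why: Catalytic asymmetric Nozaki–Hiyama–Kishi coupling, in which the isopropenylchromium species adds only to the aldehyde (ketones, enone, enol ester and free alcohol are tolerated) and the chiral sulfonamide ligand on chromium selects the aldehyde face to give the (3R)-carbinol, the last stereocentre, under reagent control.

**Compound list**
1 | cyclohepta-1,3-diene | C1=CC=CCCC1 | starting material
2 | 6,7-dioxabicyclo[3.2.2]non-8-ene (meso endoperoxide) | C1CC[C@H]2C=C[C@@H]1OO2 | intermediate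
3 | (R)-4-hydroxycyclohept-2-en-1-one | O[C@H]1C=CC(=O)CCC1 | intermediate
4 | (R)-4-(tert-butyldimethylsilyloxy)cyclohept-2-en-1-one | CC(C)(C)[Si](C)(C)O[C@H]1C=CC(=O)CCC1 | intermediate
5 | isoprene (2-methylbuta-1,3-diene) | C=CC(C)=C | starting material
6 | (4aR,5R,9aS)-5-(tert-butyldimethylsilyloxy)-3-methyl-1,4,4a,5,6,7,8,9a-octahydro-9H-benzo[7]annulen-9-one (cis-fused, silyloxy trans to the adjacent ring-fusion CH2) | O=C1CCC[C@@H](O[Si](C)(C)C(C)(C)C)[C@@H]2CC(C)=CC[C@H]12 | intermediate
7 | (4aR,5R,9aS)-5-(tert-butyldimethylsilyloxy)-3-methyl-9-methylidene-4,4a,5,6,7,8,9,9a-octahydro-1H-benzo[7]annulene | C=C1CCC[C@@H](O[Si](C)(C)C(C)(C)C)[C@@H]2CC(C)=CC[C@H]12 | intermediate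
8 | acrolein | C=CC=O | starting material
9 | 3-[(4aR,5R,9R,9aS)-5-(tert-butyldimethylsilyloxy)-3,9-dimethyl-4,4a,5,6,7,8,9,9a-octahydro-1H-benzo[7]annulen-9-yl]propanal (9-methyl cis to the 9a–CH2 bond) | O=CCC[C@@]1(C)CCC[C@@H](O[Si](C)(C)C(C)(C)C)[C@@H]2CC(C)=CC[C@H]12 | intermediate
10 | (4aR,5R,9R,9aS)-9-[2-(1,3-dioxolan-2-yl)ethyl]-3,9-dimethyl-4,4a,5,6,7,8,9,9a-octahydro-1H-benzo[7]annulen-5-ol | O1CCOC1CC[C@@]1(C)CCC[C@@H](O)[C@@H]2CC(C)=CC[C@H]12 | intermediate
11 | (4aR,9R,9aS)-9-[2-(1,3-dioxolan-2-yl)ethyl]-3,9-dimethyl-1,4,4a,6,7,8,9,9a-octahydro-5H-benzo[7]annulen-5-one | O1CCOC1CC[C@@]1(C)CCCC(=O)[C@@H]2CC(C)=CC[C@H]12 | intermediate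
12 | trimethylsilyl enol ether of 11 (C5=C6 enol ether, 4aR,9R,9aS) | O1CCOC1CC[C@@]1(C)CCC=C(O[Si](C)(C)C)[C@@H]2CC(C)=CC[C@H]12 | intermediate
13 | (4aR,9S,9aS)-9-[2-(1,3-dioxolan-2-yl)ethyl]-3,9-dimethyl-1,4,4a,8,9,9a-hexahydro-5H-benzo[7]annulen-5-one | O1CCOC1CC[C@@]1(C)CC=CC(=O)[C@@H]2CC(C)=CC[C@H]12 | intermediate
14 | (5S,6S,7R)-5-[2-(1,3-dioxolan-2-yl)ethyl]-5-methyl-6-(2-oxoethyl)-7-(2-oxopropyl)cyclohept-2-en-1-one | O1CCOC1CC[C@@]1(C)CC=CC(=O)[C@H](CC(C)=O)[C@@H]1CC=O | intermediate
15 | 3-methylbut-2-enoyl chloride | CC(C)=CC(Cl)=O | starting material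
16 | (5S,6S,7R)-5-[2-(1,3-dioxolan-2-yl)ethyl]-5-methyl-6-[(E)-2-(3-methylbut-2-enoyloxy)ethenyl]-7-(2-oxopropyl)cyclohept-2-en-1-one | O1CCOC1CC[C@@]1(C)CC=CC(=O)[C@H](CC(C)=O)[C@@H]1/C=C/OC(=O)C=C(C)C | intermediate
17 | formaldehyde | C=O | starting material
18 | (5S,6S,7R)-5-[2-(1,3-dioxolan-2-yl)ethyl]-2-(hydroxymethyl)-5-methyl-6-[(E)-2-(3-methylbut-2-enoyloxy)ethenyl]-7-(2-oxopropyl)cyclohept-2-en-1-one | O1CCOC1CC[C@@]1(C)CC=C(CO)C(=O)[C@H](CC(C)=O)[C@@H]1/C=C/OC(=O)C=C(C)C | intermediate
19 | (5S,6S,7R)-2-(hydroxymethyl)-5-methyl-6-[(E)-2-(3-methylbut-2-enoyloxy)ethenyl]-5-(3-oxopropyl)-7-(2-oxopropyl)cyclohept-2-en-1-one | O=CCC[C@@]1(C)CC=C(CO)C(=O)[C@H](CC(C)=O)[C@@H]1/C=C/OC(=O)C=C(C)C | intermediate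
20 | 2-bromopropene | C=C(C)Br | starting material
21 | (5S,6S,7R)-2-(hydroxymethyl)-5-[(3R)-3-hydroxy-4-methylpent-4-en-1-yl]-5-methyl-6-[(E)-2-(3-methylbut-2-enoyloxy)ethenyl]-7-(2-oxopropyl)cyclohept-2-en-1-one (CNP0257974.2) | C=C(C)[C@H](O)CC[C@@]1(C)CC=C(CO)C(=O)[C@H](CC(C)=O)[C@@H]1/C=C/OC(=O)C=C(C)C | target

**Step count**
Total step count: 12. Longest linear sequence: 12 steps (1 → 21); all other starting materials are used as bought.

**Steps most likely to fail**

Step 3 (Diels–Alder). The cycloheptenone is a sluggish dienophile, the silyloxy group may be lost under Lewis acid, and the kinetic cis ring fusion alpha to the ketone can epimerise.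

Step 5 (radical conjugate addition). The iron hydride may also attack the trisubstituted ring alkene, and facial selectivity at the tertiary radical may be moderate. The fallback sets out from 6. MeMgBr/CeCl3 (THF, −78 °C) gives the tertiary alcohol F1 (either epimer serves). Methyl chlorooxoacetate, Et3N and DMAP give the methyl oxalate F2, and CsOH (THF/H2O) gives the cesium oxalate F3. Visible-light photoredox decarboxylation (Ir[dF(CF3)ppy]2(dtbbpy)PF6 1 mol%, blue LED, acrolein, DME/DMF, H2O, rt) generates the same tertiary radical from the C–O bond with no metal hydride present, so no alkene can compete. Its addition to acrolein comes back to the route at aldehyde 9, which is taken on to 10 under the acid conditions of step 5.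

Step 9 (enol ester). The keto aldehyde can undergo intramolecular aldol reaction under amine base, the E/Z ratio may be modest, and the acid chloride can give some deconjugated ester. The fallback sets out from 14 and avoids any aldehyde enolate. 3-Methylbut-2-enoyl chloride 15 is added across the aldehyde C=O (ZnCl2 5 mol%, CH2Cl2, −10 °C) to give the 1-chloroalkyl ester F4. Loss of HCl with iPr2NEt (toluene, 60 °C) through the less strained anti-periplanar arrangement then gives the (E)-enol ester and comes back to the route at 16.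

**Further compounds**
F1 | step 5 | tertiary alcohol (9-hydroxy-9-methyl analogue of 6, either C9 epimer) | CC1(O)CCC[C@@H](O[Si](C)(C)C(C)(C)C)[C@@H]2CC(C)=CC[C@H]12
F2 | step 5 | methyl oxalate of F1 | COC(=O)C(=O)OC1(C)CCC[C@@H](O[Si](C)(C)C(C)(C)C)[C@@H]2CC(C)=CC[C@H]12
F3 | step 5 | cesium oxalate of F1 | [Cs+].[O-]C(=O)C(=O)OC1(C)CCC[C@@H](O[Si](C)(C)C(C)(C)C)[C@@H]2CC(C)=CC[C@H]12
F4 | step 9 | 1-chloroalkyl ester (1-chloro-2-substituted-ethyl 3-methylbut-2-enoate from 14, either epimer at the chloro carbon) | O1CCOC1CC[C@@]1(C)CC=CC(=O)[C@H](CC(C)=O)[C@@H]1CC(Cl)OC(=O)C=C(C)C
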